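## Structural features

The target is an achiral diaryl ether: two benzene rings joined only through one oxygen, which links C1 of ring A to C2 of ring B. Ring A carries three contiguous bromines on C2, C3 and C4, a single hydrogen on C5 and a methoxy group on C6. Ring B carries a free hydroxyl on C1, the aryloxy group on C2, bromines on C4 and C6 and hydrogens on C3 and C5. There is no stereocentre, and the ether axis, although flanked by three ortho substituents, is not expected to be configurationally stable, so no adjacent stereocentres have to be related. The fragile groups are the five aryl C–Br bonds (organolithiums, zerovalent palladium, hydrogenolysis), the electron-rich free phenol (oxidants) and the methyl ether (hot strong acid). The real difficulty is the crowded aryl–O–aryl bond, which any arene–arene coupling would have to form in the presence of several C–Br bonds, together with two different bromine patterns that must not cross over between the rings. The key step exploits the C1(OH)/C2(O-aryl) pair of ring B, which corresponds to the carbonyl carbon and the α-carbon of a 6-aryloxycyclohex-2-enone. The bromines on C4 and C6 lie para and ortho to that hydroxyl, where a phenol brominates unaided, so ring B can be grown as a carbocycle on an alkyl aryl ether by closing its C5–C6 bond.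

## Logic of the disconnections

**11 to 9.** The C4–Br and C6–Br bonds of ring B are cut and ring B is taken back by one dehydrogenation level, passing through 10. These two bromines sit exactly where the hydroxyl of 10 directs, while ring A is deactivated by its three halogens. The gain is that ring B becomes a non-aromatic ketone and the hindered diaryl ether becomes a secondary alkyl aryl ether. The forward step must spend three equivalents of electrophilic bromine in a defined way, one for aromatisation and two for substitution, without touching the last C–H of ring A or the methyl ether.

**9 to 7.** The C2=C3 bond of 9 (C5–C6 of ring B) is cut in the aldol sense. This turns the ring into an open chain with a methyl ketone at one end and an aldehyde at the other. The forward step needs the methyl carbon to act as the nucleophile and the aldehyde as the electrophile; since every other enolisation could only close a four-membered ring, the demand reduces to favouring ring closure over intermolecular reaction.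

**7 to 5.** The two carbonyl groups of 7 are reconnected as one C=C, which gives cyclopentene 5. The more obvious assembly of 7, conjugate addition of an α-aryloxy methyl ketone to a simple enal, was set aside. It leaves the choice between two α-carbons to the enolate, invites double addition and polymerisation of the acceptor, and exposes the keto-aldehyde to the base that made it. In 5 the positions of ketone, ether and aldehyde are fixed by the ring. The forward cleavage must spare the oxygenated arene and the allylic ether.

**5 to 2 and 4.** The O–C(sp3) bond is cut. The phenol 2 is acidic and its ortho and para carbons are all substituted, so only O-alkylation is possible. The allyl unit of 4 has its methyl group on the central carbon, so both termini are equivalent and direct, allylic or ion-pair substitution all lead to the same constitution. The demand is that a hindered phenoxide captures the activated allylic alcohol faster than elimination occurs.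

**2 to 1, and 4 to 3.** In 2 the C–Br bonds ortho and para to the hydroxyl are cut; the third bromine, para to the methoxy group, is already present in 1. Starting from the bromine-free parent of 1 would leave the site of the third bromination to a contest between the carbons para and ortho to the methoxy group, so that uncertainty is bought off with the starting material. Compound 4 is traced to 3 by removing the carbinol hydrogen; the forward reduction must be 1,2-selective.

## Other disconnections considered

Alternative 1: The cut removes four C–Br bonds at once (C2 and C4 of ring A, C4 and C6 of ring B) and replaces the C3–Br bond of ring A by C–N.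
- Forward key step: the bromine-free amino diaryl ether 2-(5-amino-2-methoxyphenoxy)phenol A2 would take up four equivalents of an electrophilic brominating agent. The amino group of A2 sends halogen to its two ortho carbons (its para carbon holds the methoxy group) and the hydroxyl does the same on ring B, which should give 2-(5-amino-4,6-dibromo-2-methoxyphenoxy)-4,6-dibromophenol A1. Diazotisation of A1 and Sandmeyer bromination would then give 11.
- In its favour: the chemistry is purely aromatic; the awkward central bromine of ring A is placed ipso; the diaryl ether of A2 is made while neither ring carries bromine, so a copper- or palladium-mediated C–O coupling has no C–Br bond to confuse it.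
- Against it: A2 is an electron-rich aminophenol ether that the brominating agent may oxidise. A1 is a weakly basic 2,6-dibromoaniline whose diazotisation needs forcing conditions in the presence of a free phenol. The ether coupling toward A2 has its nitrogen substituent meta to the reacting carbon, so it gains no activation toward nucleophilic aromatic substitution.
- Comparison: the route through A2 and A1 is probably the equal or the better of the chosen plan in step count, and equal to it in relying on the hydroxyl to direct ring B. The chosen plan avoids both an arene–arene C–O coupling and a diazonium salt, at the price of building a carbocycle and cleaving an alkene.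

Alternative 2: The cut removes C4 of ring B with its bromine, breaking C3–C4 and C4–C5.
- Forward key step: dibromocarbene A5 would add to the isolated alkene of racemic 2-(2,3,4-tribromo-6-methoxyphenoxy)cyclopent-3-en-1-one A4. The fused gem-dibromocyclopropane opens in a cyclopropyl-to-allyl ionisation, and dehydrobromination with enolisation should give 4-bromo-2-(2,3,4-tribromo-6-methoxyphenoxy)phenol A3. One ortho-bromination of A3 would complete 11.
- In its favour: the para bromine of A3 is fixed by construction and not by directing effects; aromatisation is built into the ring expansion, so no separate dehydrogenation is needed. On both points it is the better of the chosen plan. It is its equal in introducing the ether oxygen as an alkyl aryl ether.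
- Against it: A4 is a β,γ-unsaturated, doubly enolisable ketone that should slip into conjugation or be alkylated under the strongly basic haloform–hydroxide generation of A5. Neutral sources of A5 are hazardous organometallics. Access to A4 is not short, and a further bromination of A3 is still required.
- Comparison: the mechanism is less secure on a substrate such as A4, and the route through A3 is likely one or two steps longer than the chosen plan.

Alternative 3: The cut breaks C1–C6 and C2–C3 of ring B.
- Forward key step: the bis(trimethylsilyl) ketene acetal of the ring A aryloxyacetic acid, 1,2,3-tribromo-4-{[2,2-bis(trimethylsilyloxy)ethenyl]oxy}-5-methoxybenzene A8, would add to 3,5-dibromo-2H-pyran-2-one A7 in an inverse-electron-demand Diels–Alder reaction, its aryloxy-bearing carbon bonding to C6 and its acetal carbon to C3 of A7. Decarboxylative cycloreversion of the bridged lactone and elimination of one silyloxy group should give the trimethylsilyl ether of the target, [2,4-dibromo-6-(2,3,4-tribromo-6-methoxyphenoxy)phenoxy]trimethylsilane A6. Aqueous work-up would then desilylate A6 to 11.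
- In its favour: it is the most convergent plan. Both ring B bromines of A6 arrive in fixed positions with no substitution regiochemistry to argue, the polarity of A8 and A7 matches the required orientation, and the count from 2 to A6 and on to 11 could be three or four steps. On step economy and regiochemical certainty it is the better of the chosen plan, and its equal in avoiding an arene–arene C–O coupling.
- Against it: A8 is hindered at its nucleophilic carbon and moisture-sensitive, and may react stepwise by conjugate addition and ring opening instead of cycloaddition. The bridged lactone may need strong heating to decarboxylate, at which point A8 can rearrange. A7 has to be prepared. Making A8 requires a strong amide base in the presence of a polybromoarene with an acidic ring hydrogen.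
- Comparison: the route through A6 is shorter, but the chosen plan is the more conservative one, since each of its bond formations belongs to a well-explored class and its ring closure has only one possible ring size.

Key step: step 5

Remark on the chemistry: the target is achiral, so every stereogenic intermediate is carried as a racemate or a diastereomer mixture; 5-bromo-2-methoxyphenol and 2-methylcyclopent-2-en-1-one are taken as purchasable.

## Route

Step 1
Reactants: 1 5-bromo-2-methoxyphenol
Product: 2 2,3,4-tribromo-6-methoxyphenol
Conditions: Br2 (2.05 equiv), AcOH, 20 °C
Reagents that add atoms: bromine, BrBr
Why: Electrophilic aromatic bromination; the free hydroxyl activates only its para carbon and its open ortho carbon (C4 and C6 of 1), and the remaining C–H, meta to the hydroxyl and ortho to the methoxy group, should stay untouched at this stoichiometry.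

Step 2
Reactants: 3 2-methylcyclopent-2-en-1-one
Product: 4 2-methylcyclopent-2-en-1-ol (racemic)
Conditions: NaBH4, CeCl3·7H2O, MeOH, 0 °C
Reagents that add atoms: none
Why: Luche reduction; the cerium-modified borohydride should deliver hydride 1,2 to the enone carbonyl and leave the alkene, and the new carbinol centre is formed as a racemate, which is all that is needed.

Step 3
Reactants: 2 2,3,4-tribromo-6-methoxyphenol; 4 2-methylcyclopent-2-en-1-ol (racemic)
Product: 5 1,2,3-tribromo-5-methoxy-4-[(2-methylcyclopent-2-en-1-yl)oxy]benzene (racemic)
Conditions: PPh3, DIAD, THF, 0 → 20 °C
Reagents that add atoms: none
Why: Mitsunobu etherification; the acidic tribromophenol protonates the betaine readily, and its blocked ortho and para carbons leave O-alkylation as the only outcome. The two allyl termini of 4 are equivalent, so direct and allylic displacement give the same racemic ether.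

Step 4
Reactants: 5 1,2,3-tribromo-5-methoxy-4-[(2-methylcyclopent-2-en-1-yl)oxy]benzene (racemic)
Product: 7 4-(2,3,4-tribromo-6-methoxyphenoxy)-5-oxohexanal (racemic), via secondary ozonide 6 (not isolated)
Conditions: O3 (1.0 equiv), CH2Cl2, −78 °C; then PPh3, −78 → 20 °C
Reagents that add atoms: ozone, [O-][O+]=O
Why: Ozonolysis with reductive work-up (Criegee mechanism); the trisubstituted alkene is by far the most electron-rich π-system of 5, the tribrominated arene being deactivated. Cleavage of the ring C=C should unveil the methyl ketone and the aldehyde in their final positions, with the ether-bearing centre untouched.

Step 5
Reactants: 7 4-(2,3,4-tribromo-6-methoxyphenoxy)-5-oxohexanal (racemic)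
Product: 9 6-(2,3,4-tribromo-6-methoxyphenoxy)cyclohex-2-en-1-one (racemic), via aldol adduct 8 (not isolated)
Conditions: pyrrolidine (0.3 equiv), AcOH (0.3 equiv), toluene (0.02 M), 20 → 60 °C
Reagents that add atoms: none
Why: Pyrrolidinium acetate should convert the methyl ketone of 7 reversibly into its less substituted enamine (the CH3 side is favoured over the aryloxy-bearing side on steric grounds), and this nucleophile attacks the far more electrophilic aldehyde carbon intramolecularly to give, after hydrolysis, the β-hydroxy ketone 8. Loss of water from 8 by an E1cB pathway through the enol or enamine then places the new C=C in conjugation with the ketone and gives 9. The closest known reaction type is the aldol stage of a Robinson annulation, that is the cyclisation of a 5-oxohexanal to a cyclohex-2-enone. The ring closes in the 6-enolexo-exo-trig mode, which is stereoelectronically favoured; enolisation at the aryloxy-bearing carbon or at the aldehyde α-carbon could only close four-membered rings, so these reversible events drain no material. No stereocentre is created that survives: the carbinol centre of 8 disappears on dehydration and the ether-bearing centre is carried as a racemate that is erased in step 6. The selectivity required is ring closure over intermolecular aldol reaction of the aldehyde, and it is secured by the six-membered transition state together with high dilution. The aryloxy group sits α and not β to any carbanion that can form, so it cannot be expelled, and the aryl bromides are inert to a weak amine and acetic acid.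

Step 6
Reactants: 9 6-(2,3,4-tribromo-6-methoxyphenoxy)cyclohex-2-en-1-one (racemic)
Product: 11 2,4-dibromo-6-(2,3,4-tribromo-6-methoxyphenoxy)phenol, via ring B phenol 10 (not isolated)
Conditions: Br2 (3.05 equiv), AcOH, 20 → 60 °C
Reagents that add atoms: bromine, BrBr
Why: Halogenative aromatisation of a cyclohexenone followed by phenol bromination; acid-catalysed enolisation toward the ether-bearing α-carbon, bromination there and loss of HBr should give a cross-conjugated dienone that tautomerises to 10. The hydroxyl of 10 then directs two electrophilic substitutions to its open para and ortho carbons (C4 and C6 of ring B), while ring A, deactivated by three bromines, should not be attacked.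

## Compound list

1 | 5-bromo-2-methoxyphenol | COc1ccc(Br)cc1O | starting material
2 | 2,3,4-tribromo-6-methoxyphenol | COc1cc(Br)c(Br)c(Br)c1O | intermediate
3 | 2-methylcyclopent-2-en-1-one | CC1=CCCC1=O | starting material
4 | 2-methylcyclopent-2-en-1-ol (racemic) | CC1=CCCC1O | intermediate
5 | 1,2,3-tribromo-5-methoxy-4-[(2-methylcyclopent-2-en-1-yl)oxy]benzene (racemic) | COc1cc(Br)c(Br)c(Br)c1OC1CCC=C1C | intermediate
6 | 1-methyl-2-(2,3,4-tribromo-6-methoxyphenoxy)-6,7,8-trioxabicyclo[3.2.1]octane (secondary ozonide, diastereomer mixture, racemic; not isolated) | COc1cc(Br)c(Br)c(Br)c1OC1CCC2OOC1(C)O2 | intermediate
7 | 4-(2,3,4-tribromo-6-methoxyphenoxy)-5-oxohexanal (racemic) | COc1cc(Br)c(Br)c(Br)c1OC(CCC=O)C(C)=O | intermediate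
8 | 5-hydroxy-2-(2,3,4-tribromo-6-methoxyphenoxy)cyclohexan-1-one (diastereomer mixture, racemic; not isolated) | COc1cc(Br)c(Br)c(Br)c1OC1CCC(O)CC1=O | intermediate
9 | 6-(2,3,4-tribromo-6-methoxyphenoxy)cyclohex-2-en-1-one (racemic) | COc1cc(Br)c(Br)c(Br)c1OC1CCC=CC1=O | intermediate
10 | 2-(2,3,4-tribromo-6-methoxyphenoxy)phenol (not isolated) | COc1cc(Br)c(Br)c(Br)c1Oc1ccccc1O | intermediate
11 | 2,4-dibromo-6-(2,3,4-tribromo-6-methoxyphenoxy)phenol | COc1cc(Br)c(Br)c(Br)c1Oc1cc(Br)cc(Br)c1O | target

## Step count and least certain steps

Total step count: 6. Longest linear sequence: 5 steps (1 → 2 → 5 → 7 → 9 → 11; the branch from 3 is equally long).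

**Step 5 (key step).** What may go wrong: intermolecular aldol and Mannich-type oligomerisation through the aldehyde outrunning ring closure, or arrest at the aldol stage with retro-aldol opening when the dehydration is forced. Fallback, setting out from 7 and returning at 9: only the addition is carried out under mild, dilute conditions and 8 is isolated. Its secondary alcohol is converted with MsCl and Et3N into 3-oxo-4-(2,3,4-tribromo-6-methoxyphenoxy)cyclohexyl methanesulfonate F1, and F1 is eliminated with DBU by an E1cB pathway to 9. This replaces a one-flask condensation by addition, activation and elimination as separate events.

**Step 3.** What may go wrong: slow attack of the hindered, weakly nucleophilic phenoxide on the alkoxyphosphonium ion, so that elimination of the activated alcohol to a diene or alkylation of the reduced azo reagent takes over. Fallback, setting out from 4 and returning at 5: 4 is treated with cold concentrated aqueous HBr to give 5-bromo-1-methylcyclopent-1-ene F2, and 2 is alkylated with F2 (K2CO3, DMF, 0 °C) in a Williamson ether synthesis. The symmetric allyl system again makes all substitution pathways converge on 5.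

**Step 4.** What may go wrong: over-oxidation by attack of ozone on the oxygenated arene once the alkene is consumed, or abnormal fragmentation of the carbonyl oxide next to the ether oxygen with loss of a carbon. Fallback, setting out from 5 and returning at 7: catalytic OsO4 with N-methylmorpholine N-oxide in aqueous acetone should give the cis-diol 1-methyl-5-(2,3,4-tribromo-6-methoxyphenoxy)cyclopentane-1,2-diol F3, and NaIO4 in aqueous THF then cleaves the glycol of F3 to 7.

**Step 6.** What may go wrong:
- incomplete loss of HBr, so that material stalls at the bromo ketone stage;
- solvolytic loss of the aryloxy group at the α-bromo-α-aryloxy ketone stage;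
- a third substitution on ring B;
- addition of bromine across the enone alkene in competition with α-bromination, which is expected to be self-correcting, because elimination from such an adduct leaves the halogen ortho to the future hydroxyl.

Fallback, setting out from 9 and returning at 11: dehydrogenation with DDQ in dioxane at 90 °C should give 10, which is isolated and then brominated with N-bromosuccinimide (2.0 equiv, MeCN, 0 °C). Oxidation and substitution are thereby separated, and no compound outside the compound list is made, hence the entry F0.

## Further compounds

F1 | step 5 | 3-oxo-4-(2,3,4-tribromo-6-methoxyphenoxy)cyclohexyl methanesulfonate (diastereomer mixture, racemic) | COc1cc(Br)c(Br)c(Br)c1OC1CCC(OS(C)(=O)=O)CC1=O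
F2 | step 3 | 5-bromo-1-methylcyclopent-1-ene (racemic) | CC1=CCCC1Br
F3 | step 4 | 1-methyl-5-(2,3,4-tribromo-6-methoxyphenoxy)cyclopentane-1,2-diol (cis-diol, racemic, ether carbon undefined) | COc1cc(Br)c(Br)c(Br)c1OC1CC[C@H](O)[C@]1(C)O
F0 | step 6 | none | none
A1 | alternative 1 | 2-(5-amino-4,6-dibromo-2-methoxyphenoxy)-4,6-dibromophenol | COc1cc(Br)c(N)c(Br)c1Oc1cc(Br)cc(Br)c1O
A2 | alternative 1 | 2-(5-amino-2-methoxyphenoxy)phenol | COc1ccc(N)cc1Oc1ccccc1O
A3 | alternative 2 | 4-bromo-2-(2,3,4-tribromo-6-methoxyphenoxy)phenol | COc1cc(Br)c(Br)c(Br)c1Oc1cc(Br)ccc1O
A4 | alternative 2 | 2-(2,3,4-tribromo-6-methoxyphenoxy)cyclopent-3-en-1-one (racemic) | COc1cc(Br)c(Br)c(Br)c1OC1C=CCC1=O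
A5 | alternative 2 | dibromocarbene | Br[C]Br
A6 | alternative 3 | [2,4-dibromo-6-(2,3,4-tribromo-6-methoxyphenoxy)phenoxy]trimethylsilane | COc1cc(Br)c(Br)c(Br)c1Oc1cc(Br)cc(Br)c1O[Si](C)(C)C
A7 | alternative 3 | 3,5-dibromo-2H-pyran-2-one | O=C1OC=C(Br)C=C1Br
A8 | alternative 3 | 1,2,3-tribromo-4-{[2,2-bis(trimethylsilyloxy)ethenyl]oxy}-5-methoxybenzene | COc1cc(Br)c(Br)c(Br)c1OC=C(O[Si](C)(C)C)O[Si](C)(C)C
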